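Readings and results are simulated from invented constants.

common to all: electrophile 0.28 M
- Sunday's: free base 0.28 M; protonated nucleophile 0.35 M; protic impurity 0.28 M; run made earlier
- Wednesday's: free base 0.28 M; protonated nucleophile 0.55 M; protic impurity 0.28 M; run made earlier
- Monday's: free base 0.56 M; protonated nucleophile 0.252 M; protic impurity 0.28 M; run made earlier
- flask: free base 0.280 M; protonated nucleophile 0.252 M; protic impurity 0.280 M; time 40 min

- Sunday's (time / min: electrophile / %, product / %): 3.00: 90, 4; 10.0: 70, 17; 15.0: 59, 23; 25.0: 44, 31; 40.0: 31, 35; 50.0: 24, 38
- Wednesday's (time / min: electrophile / %, product / %): 4.00: 86, 7; 6.00: 79, 10; 10.0: 67, 19; 20.0: 48, 29; 30.0: 37, 38; 50.0: 24, 42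
- Monday's (time / min: electrophile / %, product / %): 10.0: 68, 17; 20.0: 47, 32; 30.0: 33, 39; 40.0: 28, 46; 50.0: 17, 50

(scatter of a reading: 1.5 percentage points)

* part of the electrophile that has reacted at 40 min
* share of the unused nucleophile that is free and not bound as protonated nucleophile, at 40 min

- the analysis behind the earlier runs scatters by 1.5 percentage points, standard deviation
- steps thought possible: electrophile + nucleophile <-> acid set free + product; nucleophile + acid set free <-> protonated nucleophile; acid set free + free base <-> salt of the base; electrophile + protic impurity -> quenched substrate
- the earlier runs do not show how much of nucleophile is bound; that part of a forecast is a guess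

- Slowness can be counted: Sunday's electrophile fell to 31% of its charge in 40.0 min, which gives an averaged pseudo-first-order constant k of 0.0293 min⁻¹ and a half-life T of 23.7 min.
- But k sags: Sunday's reading at 25.0 min gives 0.0328 min⁻¹, higher than the average. The flask is asked at the same time, so the average over that span serves: 1.69 half-lives and about 69.0% reacted.
- A second doubt: the flask charges less protonated nucleophile than Sunday's run. Sunday's and Wednesday's runs, at 0.35 M and 0.55 M, both read 24% at 50.0 min, yet 0.252 M lies below both, so this stays an extrapolation.
- Electrophile has two exits. Of Sunday's loss at 40.0 min, 49.3% is not product and is assigned to the protic impurity. Dividing T by that share gives the quench half-life Tq 48.0 min, the time to halve the electrophile by the impurity acting by itself.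
- The runs do not show how much nucleophile is bound, so this count gives no free share.
- The forecast, which says of the protonated nucleophile “it looks like a reservoir”, gives 69% reacted and 55% free.
- The flask gives 67.7% reacted and 32.3% free, so the forecast's free share stands 23 percentage points too high.

    electrophile + nucleophile ⇌ acid set free + product (K = 0.350, k = 0.280 M⁻¹ min⁻¹)
    nucleophile + acid set free ⇌ protonated nucleophile, settled at all times (K = 470 M⁻¹)
    acid set free + free base ⇌ salt of the base (K = 17000 M⁻¹, k = 8.90 M⁻¹ min⁻¹)
    electrophile + protic impurity → quenched substrate (k = 0.0640 M⁻¹ min⁻¹)

- In the flask, acid set free has a half-life against free base, by the forward step alone, of 1.7 min at 40.0 min, far shorter than the run, and at that time free base stands at 16.0% of its charge and nucleophile at 0.0509 M. The flask's 40 min make 0.833 quench half-lives. Quenched substrate in the flask stands at 34.0% of the charge. Product stands at 33.7%. For a neighbour with 0.48 M protic impurity, Tq scaled by the charges is estimated at 28.0 min; keeping Sunday's product exit, the count leaves 20.5% electrophile, and that neighbour holds 19.9%.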